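**Plan**

- The target is an achiral, C2-symmetric dimer. In each half, ring A is the benzene ring and ring B the dione ring, numbered as naphthalen-1(4H)-one.
- Retrosynthesis: the four phenols are first masked as methyl ethers. Rings B and B′ are then each cut at C1–C8a and at C2–C3, which leaves two 2-aryl-2-methylpropanoyl units and one five-carbon chain.
- Enabling feature: C1–C2–CH2–C2′–C1′ is the carbon chain of pentanedioic acid. C4 is quaternary, so the acyl carbon C3 cannot enolise. C8a is one of two equivalent positions of ring A, ortho to the oxygen at C8 and para to the oxygen at C6.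
- Forward: ring A is bought. α,α-Dimethylation, saponification and lithiation/acetylation between the methoxy groups give the aryl acid. Its chloride is condensed twice with glutaryl dichloride so that rings B and B′ arise together, and the ethers are cleaved last.
- Stereochemistry: there is no stereocentre and no double-bond geometry to set; only enol tautomers are involved.

Key step: step 5

Remark on the chemistry: the target is drawn as one of several equivalent enol tautomers of a 2,2′-methylenebis(naphthalene-1,3-dione). The route should deliver the equilibrating mixture, written throughout in the tautomer of the target SMILES.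

**Route**

Step 1
Reactants: 1 methyl 2-(3,5-dimethoxyphenyl)acetate
Product: 2 methyl 2-(3,5-dimethoxyphenyl)-2-methylpropanoate
Conditions: NaH (2.5 equiv), MeI (3 equiv), THF/DMF, 0 °C to rt
Reagents that add atoms: iodomethane, CI
Why: Two successive enolate C-alkylations of the benzylic ester should install the gem-dimethyl carbon that becomes C4; no stereocentre arises.

Step 2
Reactants: 2 methyl 2-(3,5-dimethoxyphenyl)-2-methylpropanoate
Product: 3 2-(3,5-dimethoxyphenyl)-2-methylpropanoic acid
Conditions: KOH, MeOH/H2O, reflux; then aq HCl
Reagents that add atoms: potassium hydroxide, [K+].[OH-]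
Why: Saponification of the hindered, non-enolisable ester should free the acid, whose CO2Li form shields the carbonyl from the organolithium in step 3.

Step 3
Reactants: 3 2-(3,5-dimethoxyphenyl)-2-methylpropanoic acid
Product: 5 2-(4-acetyl-3,5-dimethoxyphenyl)-2-methylpropanoic acid, via dilithiated acid 4 (not isolated)
Conditions: s-BuLi (2.3 equiv), TMEDA, THF, −78 to −20 °C; then MeC(O)N(OMe)Me, −78 °C to rt; aq HCl
Reagents that add atoms: N-methoxy-N-methylacetamide, CC(=O)N(C)OC
Why: Directed ortho-metalation should occur at the only position flanked by two methoxy groups (the future C7), since the quaternary side-chain carbon offers no competing α- or benzylic proton, and the Weinreb amide acylates the aryllithium once through its stable chelated tetrahedral adduct.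

Step 4
Reactants: 5 2-(4-acetyl-3,5-dimethoxyphenyl)-2-methylpropanoic acid
Product: 6 2-(4-acetyl-3,5-dimethoxyphenyl)-2-methylpropanoyl chloride
Conditions: (COCl)2, cat. DMF, CH2Cl2, 0 °C to rt; volatiles removed, used crude
Reagents that add atoms: oxalyl chloride, ClC(=O)C(=O)Cl
Why: Vilsmeier-catalysed acyl chloride formation is standard; the quaternary α-carbon excludes ketene formation and the aryl ketone should be inert.

Step 5
Reactants: 6 2-(4-acetyl-3,5-dimethoxyphenyl)-2-methylpropanoyl chloride (2.1 equiv); 7 glutaryl dichloride (pentanedioyl dichloride, 1 equiv)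
Product: 9 2,2′-methylenebis(7-acetyl-3-hydroxy-6,8-dimethoxy-4,4-dimethylnaphthalen-1(4H)-one), via bis(acyl chloride) diketone 8 (not isolated)
Conditions: AlCl3 (8 equiv), MeNO2, 7 premixed at 0 °C, 6 added slowly, 0 °C to rt then 40 °C; ice/aq HCl
Reagents that add atoms: none
Why: Proposed new method: AlCl3 ionises glutaryl dichloride 7 to an unhindered primary acylium ion that acylates each molecule of 6 at C8a (Friedel–Crafts, at the site ortho to one methoxy group and para to the other), and the AlCl2 enolate of the resulting aryl ketone 8 then attacks the adjacent tertiary acyl chloride through C2, so that C1–C8a and C2–C3 of rings B and B′ form in one flask and the product is held as its AlCl2 β-diketonate chelate. The closest known reaction types are the Friedel–Crafts synthesis of 1,5-diaryl-1,5-diketones from glutaryl dichloride and the AlCl3/MeNO2-mediated Dieckmann-type cyclisation that turns diacid derivatives and acyl chlorides into 2-alkylcycloalkane-1,3-diones; their merger on an arylacetyl chloride is the new element. Each six-membered ring closes by a 6-(enolendo)-exo-trig C-acylation helped by the gem-dimethyl (Thorpe–Ingold) effect, and if enol C-acylation of 7 by 6 should come first, the same ring closes by intramolecular Friedel–Crafts attack of C8a on the β-keto acylium ion, so both orders converge on 9. No stereocentre is created. The step needs cross-condensation over self-condensation and ring acylation over acylation of the acetyl enol: C4 is quaternary, so 6 has no α-hydrogen and can only be the electrophile toward C2, the two free ring positions of 6 are equivalent, and the para-acetyl group disfavours loss of CO from the tertiary acylium ion to a cumyl cation.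

Step 6
Reactants: 9 2,2′-methylenebis(7-acetyl-3-hydroxy-6,8-dimethoxy-4,4-dimethylnaphthalen-1(4H)-one)
Product: 10 2,2′-methylenebis(7-acetyl-3,6,8-trihydroxy-4,4-dimethylnaphthalen-1(4H)-one) (CNP0295164.0)
Conditions: BBr3 (10 equiv), CH2Cl2, −78 °C to rt; then H2O
Reagents that add atoms: none
Why: Every methoxy group lies ortho to a carbonyl group, so chelation-assisted Lewis-acid ether cleavage (bromide SN2 at methyl) should remove all four, while the ketones and enolised diones are only reversibly complexed; material already partly demethylated in step 5 converges here.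

**Compound list**

1 | methyl 2-(3,5-dimethoxyphenyl)acetate | COC(=O)Cc1cc(OC)cc(OC)c1 | starting material
2 | methyl 2-(3,5-dimethoxyphenyl)-2-methylpropanoate | COC(=O)C(C)(C)c1cc(OC)cc(OC)c1 | intermediate
3 | 2-(3,5-dimethoxyphenyl)-2-methylpropanoic acid | OC(=O)C(C)(C)c1cc(OC)cc(OC)c1 | intermediate
4 | lithium 2-(4-lithio-3,5-dimethoxyphenyl)-2-methylpropanoate | [Li]OC(=O)C(C)(C)c1cc(OC)c([Li])c(OC)c1 | intermediate
5 | 2-(4-acetyl-3,5-dimethoxyphenyl)-2-methylpropanoic acid | CC(=O)c1c(OC)cc(cc1OC)C(C)(C)C(=O)O | intermediate
6 | 2-(4-acetyl-3,5-dimethoxyphenyl)-2-methylpropanoyl chloride | CC(=O)c1c(OC)cc(cc1OC)C(C)(C)C(=O)Cl | intermediate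
7 | glutaryl dichloride (pentanedioyl dichloride) | ClC(=O)CCCC(=O)Cl | starting material
8 | 1,5-bis[3-acetyl-6-(1-chloro-2-methyl-1-oxopropan-2-yl)-2,4-dimethoxyphenyl]pentane-1,5-dione | CC(=O)c1c(OC)cc(C(C)(C)C(=O)Cl)c(C(=O)CCCC(=O)c2c(OC)c(C(C)=O)c(OC)cc2C(C)(C)C(=O)Cl)c1OC | intermediate
9 | 2,2′-methylenebis(7-acetyl-3-hydroxy-6,8-dimethoxy-4,4-dimethylnaphthalen-1(4H)-one) | CC(=O)c1c(OC)cc2c(c1OC)C(=O)C(CC1=C(O)C(C)(C)c3cc(OC)c(C(C)=O)c(OC)c3C1=O)=C(O)C2(C)C | intermediate
10 | 2,2′-methylenebis(7-acetyl-3,6,8-trihydroxy-4,4-dimethylnaphthalen-1(4H)-one) | CC(=O)c1c(O)cc2c(c1O)C(=O)C(CC1=C(O)C(C)(C)c3cc(O)c(C(C)=O)c(O)c3C1=O)=C(O)C2(C)C | target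

**Totals**

Total step count: 6. Longest linear sequence: 6 steps (1 to 10).

**Steps most likely to fail**

Step 5 (Proposed new method). The glutaryl unit may be lost to self-condensation or enol-lactone closure before it acylates the ring position flanked by a methoxy group and the quaternary carbon. The acetyl enol may be acylated in competition, and the tertiary acylium ion may lose CO. The fallback uses known chemistry, closes the two bonds one after the other and adds the bridge last. It sets out from 6, which should acylate Meldrum's acid (pyridine, CH2Cl2, 0 °C to rt) to give 5-[2-(4-acetyl-3,5-dimethoxyphenyl)-1-hydroxy-2-methylpropylidene]-2,2-dimethyl-1,3-dioxane-4,6-dione F1. Methanolysis in refluxing MeOH should give methyl 4-(4-acetyl-3,5-dimethoxyphenyl)-4-methyl-3-oxopentanoate F2. Intramolecular Friedel–Crafts acylation in P2O5/MeSO3H should close ring B to 7-acetyl-3-hydroxy-6,8-dimethoxy-4,4-dimethylnaphthalen-1(4H)-one F3. Two molecules of F3 should then be joined by aqueous formaldehyde (0.5 equiv, EtOH, cat. piperidine, rt) in a Knoevenagel–Michael sequence, which comes back to the route at 9.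

Step 3. The alkyllithium may add to the CO2Li group, metalation may be steered next to the side chain by the carboxylate, or the aryllithium may be quenched by proton transfer from the Weinreb amide. The fallback removes the carbonyl before metalation. It sets out from 2, which LiAlH4 (THF, 0 °C) should reduce to 2-(3,5-dimethoxyphenyl)-2-methylpropan-1-ol F4. n-BuLi (2.2 equiv, THF, 0 °C to rt) should give lithium 2-(4-lithio-3,5-dimethoxyphenyl)-2-methylpropan-1-olate F5, and N-methoxy-N-methylacetamide should convert it into 1-[4-(1-hydroxy-2-methylpropan-2-yl)-2,6-dimethoxyphenyl]ethan-1-one F6. Dess–Martin periodinane should give 2-(4-acetyl-3,5-dimethoxyphenyl)-2-methylpropanal F7, and Pinnick oxidation (NaClO2, NaH2PO4, 2-methyl-2-butene, t-BuOH/H2O) comes back to the route at 5.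

Step 6. Ether cleavage may stop short at the less well chelated methoxy groups, or the Lewis acid may trigger retro-Michael loss of the methylene bridge. The fallback deprotects before the bridge exists. It sets out from 6 and follows the fallback to step 5 through F1 and F2 to F3. BBr3 (CH2Cl2, −78 °C to rt) on this monomer should give 7-acetyl-3,6,8-trihydroxy-4,4-dimethylnaphthalen-1(4H)-one F8. Condensation of two molecules of F8 with aqueous formaldehyde (0.5 equiv, EtOH, rt), in the manner of methylene-bridged dione dimers, comes back to the route at 10.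

**Further compounds**

F1 | step 5 | 5-[2-(4-acetyl-3,5-dimethoxyphenyl)-1-hydroxy-2-methylpropylidene]-2,2-dimethyl-1,3-dioxane-4,6-dione | CC(=O)c1c(OC)cc(cc1OC)C(C)(C)C(O)=C1C(=O)OC(C)(C)OC1=O
F2 | step 5 | methyl 4-(4-acetyl-3,5-dimethoxyphenyl)-4-methyl-3-oxopentanoate | CC(=O)c1c(OC)cc(cc1OC)C(C)(C)C(=O)CC(=O)OC
F3 | step 5 | 7-acetyl-3-hydroxy-6,8-dimethoxy-4,4-dimethylnaphthalen-1(4H)-one | CC(=O)c1c(OC)cc2c(c1OC)C(=O)C=C(O)C2(C)C
F4 | step 3 | 2-(3,5-dimethoxyphenyl)-2-methylpropan-1-ol | OCC(C)(C)c1cc(OC)cc(OC)c1
F5 | step 3 | lithium 2-(4-lithio-3,5-dimethoxyphenyl)-2-methylpropan-1-olate | [Li]OCC(C)(C)c1cc(OC)c([Li])c(OC)c1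
F6 | step 3 | 1-[4-(1-hydroxy-2-methylpropan-2-yl)-2,6-dimethoxyphenyl]ethan-1-one | CC(=O)c1c(OC)cc(cc1OC)C(C)(C)CO
F7 | step 3 | 2-(4-acetyl-3,5-dimethoxyphenyl)-2-methylpropanal | CC(=O)c1c(OC)cc(cc1OC)C(C)(C)C=O
F8 | step 6 | 7-acetyl-3,6,8-trihydroxy-4,4-dimethylnaphthalen-1(4H)-one | CC(=O)c1c(O)cc2c(c1O)C(=O)C=C(O)C2(C)C
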